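The route rests on cutting the bond between C2 of the chromen-4-one (ring C) and C1′ of the B ring, which is C7 of a 2,2-dimethyl-2H-chromene. The key step exploits the C2–H of a chromone whose benzo ring (C5–C8) carries no hydrogen: flanked by ring oxygen O1 and sitting on the β-carbon of the C4 enone, it is the most acidic C–H of the fragment. One operation turns this C–H into a C–Zn bond and cross-couples it with 7-bromo-2,2-dimethyl-2H-chromene, so the complete, doubly prenylated A/C half and the pyran-fused B half are joined without prefunctionalisation. C3 is then hydroxylated and the two MOM groups are removed.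

Key step: step 5

Remark: the target has no stereocentre, and every C=C bond is either in a ring or carries two identical methyl groups, so no stereodescriptor is needed.

Step 1
Reactants: 1 2,4,6-trihydroxyacetophenone
Product: 2 1-[2,4,6-trihydroxy-3,5-bis(3-methylbut-2-en-1-yl)phenyl]ethan-1-one
Conditions: prenyl bromide (2.2 equiv), 10% aq KOH, 0 °C → rt
Reagents that add atoms: prenyl bromide (1-bromo-3-methylbut-2-ene), CC(C)=CCBr
Why: C-alkylation of the phloroglucinol-type phenolate in water should place one prenyl group on each of the two free ring carbons C3 and C5 (phenolate C-prenylation), with mono-, O- and over-alkylated material removed by chromatography.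

Step 2
Reactants: 2 1-[2,4,6-trihydroxy-3,5-bis(3-methylbut-2-en-1-yl)phenyl]ethan-1-one
Product: 3 1-[2-hydroxy-4,6-bis(methoxymethoxy)-3,5-bis(3-methylbut-2-en-1-yl)phenyl]ethan-1-one
Conditions: MOMCl (2.3 equiv), i-Pr2NEt, CH2Cl2, 0 °C → rt
Reagents that add atoms: chloromethyl methyl ether, COCCl
Why: MOM ether formation should stop at the bis-ether because the last ortho hydroxyl is hydrogen-bonded to the acetyl carbonyl and is much less nucleophilic.

Step 3
Reactants: 3 1-[2-hydroxy-4,6-bis(methoxymethoxy)-3,5-bis(3-methylbut-2-en-1-yl)phenyl]ethan-1-one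
Product: 5 5,7-bis(methoxymethoxy)-6,8-bis(3-methylbut-2-en-1-yl)-4H-chromen-4-one, via enaminone 4 (not isolated)
Conditions: DMF-DMA, toluene, 95 °C; then AcOH (5 equiv), toluene, 80 °C
Reagents that add atoms: N,N-dimethylformamide dimethyl acetal, COC(OC)N(C)C
Why: Condensation of the methyl ketone with DMF-DMA gives the enaminone, and the free phenol then closes the pyranone by 6-endo addition–elimination of dimethylamine (enaminone chromone synthesis) under acid too weak to cleave the MOM ethers.

Step 4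
Reactants: 6 3-bromophenol; 7 3-methylbut-2-enal
Product: 9 7-bromo-2,2-dimethyl-2H-chromene, via quinone methide 8 (not isolated)
Conditions: PhB(OH)2 (1 equiv), AcOH (cat.), toluene, reflux, Dean–Stark
Reagents that add atoms: none
Why: Boron-templated ortho-condensation of the phenol with the enal gives the o-quinone methide, which closes by oxa-6π electrocyclisation (2H-chromene synthesis from phenols and enals); the ortho carbon para to bromine should react because the other one is flanked by OH and Br.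

Step 5
Reactants: 5 5,7-bis(methoxymethoxy)-6,8-bis(3-methylbut-2-en-1-yl)-4H-chromen-4-one; 9 7-bromo-2,2-dimethyl-2H-chromene
Product: 11 2-(2,2-dimethyl-2H-chromen-7-yl)-5,7-bis(methoxymethoxy)-6,8-bis(3-methylbut-2-en-1-yl)-4H-chromen-4-one, via chromon-2-ylzinc chloride 10 (not isolated)
Conditions: TMPZnCl·LiCl (1.3 equiv), THF, 25 °C; then 9 (1.1 equiv), Pd(OAc)2 (2 mol%), SPhos (4 mol%), THF, 50 °C
Reagents that add atoms: none
Why: The hindered zinc amide removes the C2–H of 5 (sp2, α to ring O1 and on the β-carbon of the C4 enone) to give the chromon-2-ylzinc species, while Pd(0)/SPhos inserts into the C–Br bond of 9; transmetalation and reductive elimination then form the C2–C1′ bond. The closest known reaction type is the C2-zincation of chromones with TMPZnCl·LiCl followed by Negishi cross-coupling to flavones. No ring is closed and no stereocentre is created. The step needs C2 over C3 metalation and reaction at the aryl bromide in the presence of four alkenes: Lewis acids that steer zincation to C3 are left out, the benzo ring C5–C8 is fully substituted so no aryl C–H competes, the prenyl CH2 groups are far less acidic, and neither the trisubstituted prenyl alkenes nor the chromene C3=C4 bond should engage palladium under Negishi conditions. The zinc amide and the organozinc tolerate the C4 ketone and the MOM acetals, so the whole protected A/C half can be carried into the coupling.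

Step 6
Reactants: 11 2-(2,2-dimethyl-2H-chromen-7-yl)-5,7-bis(methoxymethoxy)-6,8-bis(3-methylbut-2-en-1-yl)-4H-chromen-4-one
Product: 14 2-(2,2-dimethyl-2H-chromen-7-yl)-3-hydroxy-5,7-bis(methoxymethoxy)-6,8-bis(3-methylbut-2-en-1-yl)-4H-chromen-4-one, via 3-lithioflavone 12 (not isolated), via flavon-3-ylboronate 13 (not isolated)
Conditions: LDA (1.3 equiv), THF, −78 °C; B(OMe)3, −78 → 0 °C; AcOH, 30% aq H2O2, 0 °C
Reagents that add atoms: hydrogen peroxide, OO
Why: LDA should lithiate C3, the only sp2 C–H next to the C4 carbonyl, and trapping as the boronate followed by oxidative 1,2-migration from boron to oxygen gives the 3-hydroxyflavone (directed lithiation–borylation–oxidation of flavones), while cold buffered peroxide leaves the electron-rich alkenes alone.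

Step 7
Reactants: 14 2-(2,2-dimethyl-2H-chromen-7-yl)-3-hydroxy-5,7-bis(methoxymethoxy)-6,8-bis(3-methylbut-2-en-1-yl)-4H-chromen-4-one
Product: 15 target
Conditions: 3 M aq HCl, MeOH, 40 °C
Reagents that add atoms: none
Why: Acid-catalysed transacetalisation of the two aryl MOM ethers to dimethoxymethane frees the C5 and C7 phenols (MOM deprotection), and dilute acid at mild temperature is expected to stay below the threshold for cyclisation of the ortho-prenyl phenols.

Compound list
1 | 2,4,6-trihydroxyacetophenone | CC(=O)c1c(O)cc(O)cc1O | starting material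
2 | 1-[2,4,6-trihydroxy-3,5-bis(3-methylbut-2-en-1-yl)phenyl]ethan-1-one | CC(=O)c1c(O)c(CC=C(C)C)c(O)c(CC=C(C)C)c1O | intermediate
3 | 1-[2-hydroxy-4,6-bis(methoxymethoxy)-3,5-bis(3-methylbut-2-en-1-yl)phenyl]ethan-1-one | CC(=O)c1c(O)c(CC=C(C)C)c(OCOC)c(CC=C(C)C)c1OCOC | intermediate
4 | (E)-3-(dimethylamino)-1-[2-hydroxy-4,6-bis(methoxymethoxy)-3,5-bis(3-methylbut-2-en-1-yl)phenyl]prop-2-en-1-one (enaminone) | CN(C)/C=C/C(=O)c1c(O)c(CC=C(C)C)c(OCOC)c(CC=C(C)C)c1OCOC | intermediate (not isolated)
5 | 5,7-bis(methoxymethoxy)-6,8-bis(3-methylbut-2-en-1-yl)-4H-chromen-4-one | O=c1ccoc2c(CC=C(C)C)c(OCOC)c(CC=C(C)C)c(OCOC)c12 | intermediate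
6 | 3-bromophenol | Oc1cccc(Br)c1 | starting material
7 | 3-methylbut-2-enal | CC(C)=CC=O | starting material
8 | (6Z)-3-bromo-6-(3-methylbut-2-en-1-ylidene)cyclohexa-2,4-dien-1-one (o-quinone methide) | O=C1C=C(Br)C=C/C1=C/C=C(C)C | intermediate (not isolated)
9 | 7-bromo-2,2-dimethyl-2H-chromene | CC1(C)C=Cc2ccc(Br)cc2O1 | intermediate
10 | [5,7-bis(methoxymethoxy)-6,8-bis(3-methylbut-2-en-1-yl)-4-oxo-4H-chromen-2-yl]zinc chloride (LiCl adduct) | O=c1cc([Zn]Cl)oc2c(CC=C(C)C)c(OCOC)c(CC=C(C)C)c(OCOC)c12 | intermediate (not isolated)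
11 | 2-(2,2-dimethyl-2H-chromen-7-yl)-5,7-bis(methoxymethoxy)-6,8-bis(3-methylbut-2-en-1-yl)-4H-chromen-4-one | O=c1cc(-c2ccc3c(c2)OC(C)(C)C=C3)oc2c(CC=C(C)C)c(OCOC)c(CC=C(C)C)c(OCOC)c12 | intermediate
12 | 3-lithio derivative of 11 | [Li]c1c(-c2ccc3c(c2)OC(C)(C)C=C3)oc2c(CC=C(C)C)c(OCOC)c(CC=C(C)C)c(OCOC)c2c1=O | intermediate (not isolated)
13 | dimethyl [2-(2,2-dimethyl-2H-chromen-7-yl)-5,7-bis(methoxymethoxy)-6,8-bis(3-methylbut-2-en-1-yl)-4-oxo-4H-chromen-3-yl]boronate | COB(OC)c1c(-c2ccc3c(c2)OC(C)(C)C=C3)oc2c(CC=C(C)C)c(OCOC)c(CC=C(C)C)c(OCOC)c2c1=O | intermediate (not isolated)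
14 | 2-(2,2-dimethyl-2H-chromen-7-yl)-3-hydroxy-5,7-bis(methoxymethoxy)-6,8-bis(3-methylbut-2-en-1-yl)-4H-chromen-4-one | O=c1c(O)c(-c2ccc3c(c2)OC(C)(C)C=C3)oc2c(CC=C(C)C)c(OCOC)c(CC=C(C)C)c(OCOC)c12 | intermediate
15 | 2-(2,2-dimethyl-2H-chromen-7-yl)-3,5,7-trihydroxy-6,8-bis(3-methylbut-2-en-1-yl)-4H-chromen-4-one | CC(C)=CCc1c(O)c(CC=C(C)C)c2oc(-c3ccc4c(c3)OC(C)(C)C=C4)c(O)c(=O)c2c1O | target

Total step count: 7. Longest linear sequence: 6 (steps 1, 2, 3, 5, 6, 7).

Steps most likely to fail

Step 5. The zincation may stall on the electron-rich chromone, chelation by the C4 carbonyl and the C5 MOM ether may steer the base towards C3, or the hindered organozinc may transmetalate so slowly that protodemetalation wins. The fallback brings the aryl–C2 bond in ready-made through a diketone. It sets out from bromide 9 and acetophenone 3. Palladium-catalysed methoxycarbonylation of 9 (CO 1 atm, MeOH, Pd(OAc)2/dppf, Et3N, 70 °C) should give methyl 2,2-dimethyl-2H-chromene-7-carboxylate F1. Claisen condensation of F1 with the dianion of 3 (LiHMDS, THF, −78 °C → rt) should give 1-(2,2-dimethyl-2H-chromen-7-yl)-3-[2-hydroxy-4,6-bis(methoxymethoxy)-3,5-bis(3-methylbut-2-en-1-yl)phenyl]propane-1,3-dione F2. Cyclodehydration (NaOAc, AcOH, 90 °C) comes back to the route at flavone 11.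

Step 6. The C3 anion may fragment by β-elimination of the O1 phenoxide, LDA may instead remove a benzylic–allylic proton of a prenyl group, or the oxidant may attack the electron-rich alkenes. The fallback puts the C3 oxygen in before the coupling and sets out from chromone 5. Nucleophilic epoxidation of the electron-poor C2=C3 bond (30% H2O2, NaOH, CH2Cl2/MeOH, 0 °C) should give racemic 2,3-epoxy-5,7-bis(methoxymethoxy)-6,8-bis(3-methylbut-2-en-1-yl)chroman-4-one F3. Isomerisation of the epoxy ketone to the enol of the 1,2-diketone (p-TsOH cat., CH2Cl2, 0 °C) should give 3-hydroxy-5,7-bis(methoxymethoxy)-6,8-bis(3-methylbut-2-en-1-yl)-4H-chromen-4-one F4. MOMCl/i-Pr2NEt should give 3,5,7-tris(methoxymethoxy)-6,8-bis(3-methylbut-2-en-1-yl)-4H-chromen-4-one F5. Under the conditions of step 5 the C2–H, now flanked by O1 and the C3 ether, should be zincated to [3,5,7-tris(methoxymethoxy)-6,8-bis(3-methylbut-2-en-1-yl)-4-oxo-4H-chromen-2-yl]zinc chloride F6 and coupled with 9 to 2-(2,2-dimethyl-2H-chromen-7-yl)-3,5,7-tris(methoxymethoxy)-6,8-bis(3-methylbut-2-en-1-yl)-4H-chromen-4-one F7. The conditions of step 7 then come back to the route at target 15.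

Step 7. Once the phenols are free, protonation of a flanking prenyl alkene can lead to ring closure to a chroman, and acid can add methanol or water to the alkenes. The fallback avoids protic acid and sets out from 14. TMSOTf and 2,2′-bipyridyl (CH2Cl2, 0 °C) should exchange the MOM acetals for silyl ethers and silylate the C3 hydroxyl, giving 2-(2,2-dimethyl-2H-chromen-7-yl)-6,8-bis(3-methylbut-2-en-1-yl)-3,5,7-tris(trimethylsilyloxy)-4H-chromen-4-one F8. Neutral hydrolysis on aqueous work-up (H2O, THF, rt) comes back to the route at target 15.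

Further compounds
F1 | step 5 | methyl 2,2-dimethyl-2H-chromene-7-carboxylate | COC(=O)c1ccc2c(c1)OC(C)(C)C=C2
F2 | step 5 | 1-(2,2-dimethyl-2H-chromen-7-yl)-3-[2-hydroxy-4,6-bis(methoxymethoxy)-3,5-bis(3-methylbut-2-en-1-yl)phenyl]propane-1,3-dione | O=C(CC(=O)c1ccc2c(c1)OC(C)(C)C=C2)c1c(O)c(CC=C(C)C)c(OCOC)c(CC=C(C)C)c1OCOC
F3 | step 6 | 2,3-epoxy-5,7-bis(methoxymethoxy)-6,8-bis(3-methylbut-2-en-1-yl)chroman-4-one (racemic, cis-fused, relative configuration shown) | O=C1[C@H]2O[C@H]2Oc2c(CC=C(C)C)c(OCOC)c(CC=C(C)C)c(OCOC)c12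
F4 | step 6 | 3-hydroxy-5,7-bis(methoxymethoxy)-6,8-bis(3-methylbut-2-en-1-yl)-4H-chromen-4-one | O=c1c(O)coc2c(CC=C(C)C)c(OCOC)c(CC=C(C)C)c(OCOC)c12
F5 | step 6 | 3,5,7-tris(methoxymethoxy)-6,8-bis(3-methylbut-2-en-1-yl)-4H-chromen-4-one | COCOc1coc2c(CC=C(C)C)c(OCOC)c(CC=C(C)C)c(OCOC)c2c1=O
F6 | step 6 | [3,5,7-tris(methoxymethoxy)-6,8-bis(3-methylbut-2-en-1-yl)-4-oxo-4H-chromen-2-yl]zinc chloride | COCOc1c([Zn]Cl)oc2c(CC=C(C)C)c(OCOC)c(CC=C(C)C)c(OCOC)c2c1=O
F7 | step 6 | 2-(2,2-dimethyl-2H-chromen-7-yl)-3,5,7-tris(methoxymethoxy)-6,8-bis(3-methylbut-2-en-1-yl)-4H-chromen-4-one | COCOc1c(-c2ccc3c(c2)OC(C)(C)C=C3)oc2c(CC=C(C)C)c(OCOC)c(CC=C(C)C)c(OCOC)c2c1=O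
F8 | step 7 | 2-(2,2-dimethyl-2H-chromen-7-yl)-6,8-bis(3-methylbut-2-en-1-yl)-3,5,7-tris(trimethylsilyloxy)-4H-chromen-4-one | C[Si](C)(C)Oc1c(-c2ccc3c(c2)OC(C)(C)C=C3)oc2c(CC=C(C)C)c(O[Si](C)(C)C)c(CC=C(C)C)c(O[Si](C)(C)C)c2c1=O
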